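Target is what I count in four flasks that differ in temperature.

all flasks: starting material 1.4 M; time 50 min

| run | temperature |
|---|---|
| maple | 65 °C |
| oak | 25 °C |
| birch | 5 °C |
| cedar | 45 °C |

    starting material + target → side product (k1 = 3.98 × 10⁻⁴ M⁻¹ s⁻¹, Ea1 = 63.0 kJ mol⁻¹)
    starting material ⇌ target + released group (K2 = 2.6 M, k2 = 0.0144 s⁻¹, Ea2 = 86.0 kJ mol⁻¹, ΔH2 = −29.0 kJ mol⁻¹)
    released group → by-product carried off (k3 = 1.41 × 10⁻⁴ s⁻¹, Ea3 = 99.0 kJ mol⁻¹)
    (constants at 25 °C)

- percentages count the starting material that a species holds: one side product counts as two
- the constants hold at 25 °C; other temperatures follow from the activation energies and enthalpies

* which flask leads in amount of target, in percent of the starting material charged ("all alike" within 1.5 percentage points) (maple / oak / birch / cedar / all alike)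
* how much target is there at the end, in percent of the starting material charged: maple
* how much target is there at the end, in percent of the starting material charged: oak
* how much target is there at the end, in percent of the starting material charged: birch
* how much target is there at the end, in percent of the starting material charged: cedar

I reckon birch by hand, because its equilibrium constant of 6.03 M is higher than maple's 0.652 M. There the side-product step can be treated as a slow drain on a pre-equilibrium. The same reciprocal-temperature gap links all the constants, so I scale them from the change in the equilibrium constant. The forward constant becomes 0.00119 s⁻¹, and the side-product constant becomes 6.40 × 10⁻⁵ M⁻¹ s⁻¹.

With target equal to released group, equilibrium in birch puts 1.17 M into target, which is 83.7% of the charge. The linearised relaxation rate is 0.00165 s⁻¹, a half-life of 7.00 min, shorter than the 50 min allowed.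

So birch can rest near equilibrium while side product forms. A first pass at those amounts gives 0.0513 M of side product. Each unit removes one starting material and one target, and its released group stays behind. Going round again with that loss lowers target to 1.09 M.

My carried quantity is the leak, the rate of side-product formation at the shifted equilibrium, 8.66 × 10⁻⁴ M min⁻¹.

The weak link is the approach, when starting material and target stand together at a larger product than at rest. Integrating an exponential approach adds 0.0163 M. Side product is then 0.0596 M, and target is 1.08 M. I commit to 77.0% for birch, setting aside the released group carried off. I carry no reckoning for the other flasks.

The forecast names birch, with 47.7% for maple, 50.3% for oak, 75.6% for birch and 41% for cedar, and says birch “nearly reaches equilibrium”.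

The simulation gives 47.6% for maple, 50.3% for oak, 76.7% for birch and 40.3% for cedar, so birch leads.

In maple the side-product step is the main reason for the missing target: the run without that step ends at >99.9% of target instead of 47.6%. In birch the same step is a part of the shortfall: the run without it ends at 83.2% of target instead of 76.7%, a difference of 6.5 percentage points.

Now take birch left until 2.0 h. The leak gives 0.120 M of side product, which is 17.2% of the charge, and the shifted equilibrium then gives 70.0% target. The computed flask holds 16.1% side product and 71.7% target.

All constants were set for the occasion; the result is computed.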